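**Remark on the chemistry.** Ring B is labelled O1, C2–C6 and ring A C1'–C6', as in the name of 14. The C4' carbinol configuration written for 7–13 is the one expected from attack anti to chlorine; either epimer should converge on 14 in step 9.

## Analysis of the target

Target 14 is a C15 bisabolane in which an oxane (ring B) is joined through C2 to C1' of a cyclohexane (ring A). Ring B has a fully substituted C2 (methyl, ring A), an axial hydroxyl at C3, an equatorial bromine at C5 and a gem-dimethyl C6. The ring oxygen is therefore flanked by two quaternary carbons, and C5–Br is a neopentyl position that cannot be reached by substitution with inversion. Ring A has a tertiary bromide at C4' and a secondary chloride at C3', trans-diaxial, with the C4' methyl and the C1' substituent equatorial. Of the six stereocentres (2S,3S,5S,1'R,3'S,4'S), C1'–C2–C3 are contiguous, C5 is trans to C3 across ring B, and C3'/C4' lie across ring A from C1'. The central difficulty is C1': without the halogens ring A is symmetric, so C1' is stereogenic only through which side of the ring carries chlorine, and 1,2-induction between C1' and C2 has nothing to work with. The second difficulty is the halogen pattern, bromine on the tertiary and chlorine on the secondary carbon, which is the reverse of what BrCl addition to a trisubstituted olefin gives. The tertiary bromide (ionisation, elimination), the vicinal Br/Cl pair (reductive elimination) and the β-bromo ether require late steps that are non-basic and non-reducing.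

## Retrosynthetic reasoning

**14 to 13.** The C4'–Br bond is cut last because the tertiary bromide is the most fragile group. In the forward sense the tertiary carbinol of 13 is ionised and bromide is delivered anti to the axial C3' chlorine, which bridges the cation. The outcome does not depend on the carbinol configuration, and the silyl ether falls off in the same operation.

**13 to 12.** Ring B is opened at O1–C6 together with C5–Br. The forward reaction is a bromonium-induced 6-endo etherification by the tertiary C2 hydroxyl onto a prenyl-type olefin. It forms the hindered ether and the neopentyl C–Br bond at once and has to set C5.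

**12 to 11 to 10.** The silyl group on O3 is there only to keep that oxygen out of the etherification. The C5=C6 olefin of 11 is traced to the terminal olefin of 10 by cross metathesis, which avoids a prenyl nucleophile that would add through its γ-carbon.

**10 to 8.** The C3–C4 bond is cut. An allyl nucleophile adds to aldehyde 9, generated in the flask from ester 8. The C2 oxygen chelates and the methyl/ring A size difference at C2 has to set C3.

**8 to 6 to 4.** The C4'–CH3 bond comes from a methyl nucleophile and ketone 6. The C3'–Cl bond comes from enolate 5, which is formed only across C3'–C4' because it arises by conjugate reduction of enone 4. The double bond of 4 thus decides which side of ring A is halogenated, and the C1' substituent directs axial chlorination.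

**4 to 2 + 3 (key).** The inter-ring bond C2–C1' is cut. This is the only place where C2 and C1' can be created together, and where ring A can be brought in as a 4-substituted cyclohex-2-enone that already marks C3' and C4'. The forward reaction must control the ketone face of 3 (C2), the relative topicity at the γ-carbon of 2 (C1'), and γ- over α-attack.

**2 to 1.** The dienyl silyl ether is the thermodynamic silylation product of the enone.

## Alternatives that were turned down

**Alternative 1:** (textbook) Disconnection of O1–C6/C5–Br and of both carbon–halogen bonds of ring A, back to diene diol A1. Forward: bromoetherification of A1 to bromoether A2, then BrCl addition across C3'=C4'.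
- BrCl reacts as a bromonium ion that chloride opens at the tertiary carbon in the diaxial Markovnikov sense. The expected product is A3 (tertiary chloride, secondary bromide), a constitutional isomer of 14.
- The required isomer needs anti-Markovnikov opening of the bromonium ion on the other face, and C1', three bonds away, gives no facial bias.
- A1 itself needs C1' and C2 made independently, so the hard problem is only moved upstream, and isomers would have to be separated at the last step.

**Alternative 2:** Disconnection of ring A at C1'–C2' and C5'–C6' by a catalytic asymmetric Diels–Alder reaction of isoprene with an acrylate or vinyl ketone, leading to ketone A4.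
- This sets C1' alone. C2 must then be made by addition to the C2 ketone next to a stereocentre whose two ring branches are identical for three bonds, so no useful 1,2-induction is available.
- Ring A arrives as the trisubstituted olefin, which forces the unfavourable halonium chemistry of alternative 1.

**Alternative 3:** Disconnection of C2–C1' by an Ireland–Claisen rearrangement of cyclohexenyl ester A5 to acid A6, carrying chirality from the cyclohexenol carbinol to the vicinal pair.
- It needs an enantioenriched cyclohexenol and a protected lactic acid.
- Cyclohexenyl esters can rearrange through chair or boat arrangements, which makes the C2/C1' relationship less predictable.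
- A6 has no oxygen at C4'. An allylic oxidation would have to compete with the tertiary allylic C1'–H, and a protecting group must be put on and taken off.
- The cost is at least four more steps than an aldol union that delivers the enone directly.

Key step: step 2

## Route

**Step 1**
Reactants: 1 cyclohex-2-en-1-one
Product: 2 (cyclohexa-1,3-dien-1-yloxy)trimethylsilane
Conditions: Me3SiCl, Et3N, DMF, 80 °C
Reagents that add atoms: chlorotrimethylsilane, C[Si](C)(C)Cl
Why: Silylation under equilibrating conditions (amine hydrochloride, heat) should favour the through-conjugated dienyl ether formed by γ-deprotonation, as in thermodynamic enol ether formation from cyclic enones; no stereocentre is created.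

**Step 2**
Reactants: 2 (cyclohexa-1,3-dien-1-yloxy)trimethylsilane, 3 methyl pyruvate (methyl 2-oxopropanoate)
Product: 4 methyl (2S)-2-[(1R)-4-oxocyclohex-2-en-1-yl]-2-[(trimethylsilyl)oxy]propanoate
Conditions: Cu(OTf)2 (10 mol %), 2,2'-(propane-2,2-diyl)bis[(4S)-4-tert-butyl-4,5-dihydrooxazole] (11 mol %), CH2Cl2, −78 °C; non-acidic work-up
Reagents that add atoms: none
Why: The divalent copper centre of the Cu(OTf)2/bisoxazoline catalyst binds 3 through ketone and ester oxygens in a square-planar chelate, and the γ-carbon of 2 attacks the activated ketone, either in an open Mukaiyama-type transition state or in a highly asynchronous [4+2]-like arrangement that collapses; silyl transfer to the tertiary alkoxide releases 4 and the catalyst (vinylogous Mukaiyama aldol addition). The closest known reaction type is the Cu(OTf)2/bisoxazoline-catalysed aldol addition of enol silanes and 2-silyloxyfurans to pyruvate esters, together with the γ-selective Lewis-acid reactions of silyl dienol ethers of cyclohexenones. No ring is closed: ring A arrives preformed and the new bond is C2–C1'. C2 is controlled by the ligand, whose tert-butyl group should leave the si face of the chelated ketone open and give (2S); the antipodal ligand would be used if the sense proved opposite. C1' is controlled by relative topicity: the pyruvate methyl, not the chelated ester, should lie over the diene, which places the ester anti to C2' and the methyl anti to C6' across the new bond and gives (1'R) with (2S). The step also needs γ- over α-selectivity, which the larger terminal coefficient and the hindrance of the α-carbon next to OSiMe3 should secure. The C2'=C3' double bond of the product marks C3' as the future chlorine-bearing carbon, so the desymmetrisation of ring A is settled in the same operation.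

**Step 3**
Reactants: 4 methyl (2S)-2-[(1R)-4-oxocyclohex-2-en-1-yl]-2-[(trimethylsilyl)oxy]propanoate
Product: 6 methyl (2S)-2-[(1R,3S)-3-chloro-4-oxocyclohexyl]-2-[(trimethylsilyl)oxy]propanoate, via lithium enolate 5 (not isolated)
Conditions: LiBH(s-Bu)3, THF, −78 °C; then N-chlorosuccinimide, −78 to −40 °C; NH4Cl (aq)
Reagents that add atoms: N-chlorosuccinimide, O=C1CCC(=O)N1Cl
Why: 1,4-Reduction of the β-unsubstituted enone by the hindered borohydride gives enolate 5 only across C3'–C4', so chlorination can occur only at C3'. Axial attack on the half-chair with the C1' substituent equatorial should place chlorine trans to C1'; the low temperature prevents enolate equilibration to C5', and the ester has no α-hydrogen.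

**Step 4**
Reactants: 6 methyl (2S)-2-[(1R,3S)-3-chloro-4-oxocyclohexyl]-2-[(trimethylsilyl)oxy]propanoate
Product: 8 methyl (2S)-2-[(1R,3S,4R)-3-chloro-4-hydroxy-4-methylcyclohexyl]-2-hydroxypropanoate, via magnesium alkoxide 7 (not isolated)
Conditions: MeMgBr, THF, −78 °C; then 1 M HCl, THF, 0 °C
Reagents that add atoms: methylmagnesium bromide, C[Mg]Br
Why: Grignard 1,2-addition to the α-chloro ketone, which is far more electrophilic than the hindered α-silyloxy ester. Attack anti to the axial C–Cl bond (Felkin–Anh polar model) should give the axial methyl group; the cold quench avoids rearrangement of the halohydrin alkoxide, and dilute acid removes the trimethylsilyl ether.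

**Step 5**
Reactants: 8 methyl (2S)-2-[(1R,3S,4R)-3-chloro-4-hydroxy-4-methylcyclohexyl]-2-hydroxypropanoate
Product: 10 (2S,3S)-2-[(1R,3S,4R)-3-chloro-4-hydroxy-4-methylcyclohexyl]hex-5-ene-2,3-diol, via aldehyde 9 (not isolated)
Conditions: i-Bu2AlH (3.2 equiv), CH2Cl2, −78 °C; then CH2=CHCH2MgBr, Et2O, −78 to −30 °C; aqueous potassium sodium tartrate
Reagents that add atoms: allylmagnesium bromide, C=CC[Mg]Br
Why: One-pot partial reduction and Grignard addition of an α-oxygenated ester. Aldehyde 9 is held in a five-membered chelate with the C2 alkoxide oxygen (Cram chelate model), and allyl should attack C3 from the face of the C2 methyl, anti to ring A, to give (3S).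

**Step 6**
Reactants: 10 (2S,3S)-2-[(1R,3S,4R)-3-chloro-4-hydroxy-4-methylcyclohexyl]hex-5-ene-2,3-diol
Product: 11 (2S,3S)-2-[(1R,3S,4R)-3-chloro-4-hydroxy-4-methylcyclohexyl]-6-methylhept-5-ene-2,3-diol
Conditions: second-generation Grubbs catalyst (1,3-dimesitylimidazolidin-2-ylidene)(PCy3)Cl2Ru=CHPh (5 mol %), 2-methylbut-2-ene (large excess), CH2Cl2, 40 °C
Reagents that add atoms: 2-methylbut-2-ene, CC=C(C)C
Why: Olefin cross metathesis of a terminal alkene with 2-methylbut-2-ene should give the trisubstituted prenyl-type olefin. Free hydroxyls and the alkyl chloride are tolerated and no stereocentre is touched.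

**Step 7**
Reactants: 11 (2S,3S)-2-[(1R,3S,4R)-3-chloro-4-hydroxy-4-methylcyclohexyl]-6-methylhept-5-ene-2,3-diol
Product: 12 (2S,3S)-2-[(1R,3S,4R)-3-chloro-4-hydroxy-4-methylcyclohexyl]-6-methyl-3-[(triethylsilyl)oxy]hept-5-en-2-ol
Conditions: Et3SiCl, imidazole, DMF, 0 °C
Reagents that add atoms: chlorotriethylsilane, CC[Si](Cl)(CC)CC
Why: Silylation should select the secondary C3 hydroxyl over the two tertiary hydroxyls on steric grounds. The silyl ether blocks 5-endo attack of O3 in step 8 and is removed in step 9.

**Step 8**
Reactants: 12 (2S,3S)-2-[(1R,3S,4R)-3-chloro-4-hydroxy-4-methylcyclohexyl]-6-methyl-3-[(triethylsilyl)oxy]hept-5-en-2-ol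
Product: 13 (1R,2S,4R)-4-[(2S,3S,5S)-5-bromo-2,6,6-trimethyl-3-[(triethylsilyl)oxy]oxan-2-yl]-2-chloro-1-methylcyclohexan-1-ol
Conditions: 2,4,4,6-tetrabromocyclohexa-2,5-dien-1-one (1.1 equiv), CH3NO2, −20 to 0 °C, dark
Reagents that add atoms: 2,4,4,6-tetrabromocyclohexa-2,5-dien-1-one, O=C1C(Br)=CC(Br)(Br)C=C1Br
Why: Bromonium-induced etherification: the tertiary C2 hydroxyl opens the C5–C6 bromonium ion at the tertiary C6 (6-endo, Markovnikov, anti addition), so bromine is equatorial in the chair. The chair with ring A equatorial and the C3 silyloxy group axial avoids a syn-diaxial clash between ring A and a C6 methyl and should give (5S).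

**Step 9**
Reactants: 13 (1R,2S,4R)-4-[(2S,3S,5S)-5-bromo-2,6,6-trimethyl-3-[(triethylsilyl)oxy]oxan-2-yl]-2-chloro-1-methylcyclohexan-1-ol
Product: 14 (2S,3S,5S)-5-bromo-2-[(1R,3S,4S)-4-bromo-3-chloro-4-methylcyclohexyl]-2,6,6-trimethyloxan-3-ol
Conditions: Me3SiBr (3 equiv), CH2Cl2, −20 to 0 °C; then MeOH, 0 °C
Reagents that add atoms: bromotrimethylsilane, C[Si](C)(C)Br
Why: Ionising substitution of the tertiary alcohol: the C4' cation is bridged by the axial C3' chlorine and bromide should enter axially anti to it, giving the trans-diaxial bromochloride from either carbinol epimer. The methanol quench liberates HBr, which removes the triethylsilyl ether.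

## Compound list

1 | cyclohex-2-en-1-one | O=C1C=CCCC1 | starting material
2 | (cyclohexa-1,3-dien-1-yloxy)trimethylsilane | C[Si](C)(C)OC1=CC=CCC1 | intermediate
3 | methyl pyruvate (methyl 2-oxopropanoate) | COC(=O)C(C)=O | starting material
4 | methyl (2S)-2-[(1R)-4-oxocyclohex-2-en-1-yl]-2-[(trimethylsilyl)oxy]propanoate | COC(=O)[C@@](C)(O[Si](C)(C)C)[C@@H]1CCC(=O)C=C1 | intermediate
5 | lithium (4R)-4-[(2S)-1-methoxy-1-oxo-2-[(trimethylsilyl)oxy]propan-2-yl]cyclohex-1-en-1-olate | [Li+].COC(=O)[C@@](C)(O[Si](C)(C)C)[C@@H]1CCC([O-])=CC1 | intermediate (not isolated)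
6 | methyl (2S)-2-[(1R,3S)-3-chloro-4-oxocyclohexyl]-2-[(trimethylsilyl)oxy]propanoate | COC(=O)[C@@](C)(O[Si](C)(C)C)[C@@H]1CCC(=O)[C@@H](Cl)C1 | intermediate
7 | bromomagnesium (1R,2S,4R)-2-chloro-4-[(2S)-1-methoxy-1-oxo-2-[(trimethylsilyl)oxy]propan-2-yl]-1-methylcyclohexan-1-olate | COC(=O)[C@@](C)(O[Si](C)(C)C)[C@@H]1CC[C@@](C)([O-])[C@@H](Cl)C1.[Mg+2].[Br-] | intermediate (not isolated)
8 | methyl (2S)-2-[(1R,3S,4R)-3-chloro-4-hydroxy-4-methylcyclohexyl]-2-hydroxypropanoate | COC(=O)[C@@](C)(O)[C@@H]1CC[C@@](C)(O)[C@@H](Cl)C1 | intermediate
9 | (2S)-2-[(1R,3S,4R)-3-chloro-4-hydroxy-4-methylcyclohexyl]-2-hydroxypropanal | O=C[C@@](C)(O)[C@@H]1CC[C@@](C)(O)[C@@H](Cl)C1 | intermediate (not isolated)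
10 | (2S,3S)-2-[(1R,3S,4R)-3-chloro-4-hydroxy-4-methylcyclohexyl]hex-5-ene-2,3-diol | C=CC[C@H](O)[C@@](C)(O)[C@@H]1CC[C@@](C)(O)[C@@H](Cl)C1 | intermediate
11 | (2S,3S)-2-[(1R,3S,4R)-3-chloro-4-hydroxy-4-methylcyclohexyl]-6-methylhept-5-ene-2,3-diol | CC(C)=CC[C@H](O)[C@@](C)(O)[C@@H]1CC[C@@](C)(O)[C@@H](Cl)C1 | intermediate
12 | (2S,3S)-2-[(1R,3S,4R)-3-chloro-4-hydroxy-4-methylcyclohexyl]-6-methyl-3-[(triethylsilyl)oxy]hept-5-en-2-ol | CC(C)=CC[C@H](O[Si](CC)(CC)CC)[C@@](C)(O)[C@@H]1CC[C@@](C)(O)[C@@H](Cl)C1 | intermediate
13 | (1R,2S,4R)-4-[(2S,3S,5S)-5-bromo-2,6,6-trimethyl-3-[(triethylsilyl)oxy]oxan-2-yl]-2-chloro-1-methylcyclohexan-1-ol | CC1(C)O[C@@](C)([C@@H]2CC[C@@](C)(O)[C@@H](Cl)C2)[C@@H](O[Si](CC)(CC)CC)C[C@@H]1Br | intermediate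
14 | (2S,3S,5S)-5-bromo-2-[(1R,3S,4S)-4-bromo-3-chloro-4-methylcyclohexyl]-2,6,6-trimethyloxan-3-ol | CC1(C)O[C@@](C)([C@@H]2CC[C@](C)(Br)[C@@H](Cl)C2)[C@@H](O)C[C@@H]1Br | target

## Step count and least certain steps

Total step count: 9. Longest linear sequence: 9 steps (from 1).

**Step 2 (key step).** The most likely failure is insufficient control of relative topicity at C1', because the open and the [4+2]-like transition states may be close in energy; attack through the α-carbon of 2 is a second possibility. Face selection at C2 is the better-controlled element. The fallback sets out from 4 obtained as a mixture of C1' epimers. Hydrogenation (H2, Pd/C, EtOAc) would erase the ring stereocentre and converge both epimers on saturated ketone F1. Desymmetrising enolisation with lithium (S,S)-bis(1-phenylethyl)amide and Me3SiCl (in situ quench, THF, −100 °C; the antipodal base if the sense proved opposite) would give silyl enol ether F2. N-Chlorosuccinimide would then return the route to 6. C1' would thus be set by reagent control instead of by the aldol.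

**Step 8.** The likely failures are competing 5-exo closure to a tetrahydrofuran, participation of the silylated O3, and poor face selection in bromonium formation, since both chair arrangements carry a syn-diaxial interaction. The fallback sets out from 12. Shi epoxidation, with the ketone enantiomer that delivers the (R)-epoxide, would give epoxide F4. Opening with Li2NiBr4 (THF, 0 °C) at the less hindered secondary carbon with inversion would give bromohydrin F5. Acid-induced ionisation of the tertiary hydroxyl with bromine participation (BF3·OEt2 cat., CH2Cl2, −20 °C) would generate a configurationally defined bromonium ion that the C2 hydroxyl traps, returning the route to 13 with C5 fixed by the reagent.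

**Step 9.** The likely failures are proton loss or ring contraction during the unassisted ionisation of the equatorial, inductively deactivated C–O bond, and acid opening of ring B through bromine participation. The fallback sets out from 13. Dehydration with SOCl2/pyridine (0 °C), in which only methyl hydrogens are antiperiplanar to the equatorial leaving group, would give exocyclic alkene F6. Markovnikov addition of HBr (CH2Cl2, −78 °C), then MeOH to remove the silyl ether, would give 14. The chlorine-bridged cation would then be reached by alkene protonation at a temperature where ring B is inert.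

**Step 5.** The likely failures are over-reduction of 9 before the allyl reagent arrives and erosion of chelate control by the aluminium alkoxide. The fallback sets out from 8. Reduction with LiBH4 (THF, 0 °C) would give triol F3. Oxidation of the primary alcohol with SO3·pyridine/DMSO/i-Pr2NEt would give 9, now isolated. Reagent-controlled allylboration with the antipode of B-allyldiisopinocampheylborane that delivers (3S) (Et2O, −78 °C; oxidative work-up) would return the route to 10.

## Further compounds

F1 | step 2 | methyl (2S)-2-(4-oxocyclohexyl)-2-[(trimethylsilyl)oxy]propanoate | COC(=O)[C@@](C)(O[Si](C)(C)C)C1CCC(=O)CC1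
F2 | step 2 | methyl (2S)-2-[(1R)-4-[(trimethylsilyl)oxy]cyclohex-3-en-1-yl]-2-[(trimethylsilyl)oxy]propanoate | COC(=O)[C@@](C)(O[Si](C)(C)C)[C@@H]1CCC(O[Si](C)(C)C)=CC1
F3 | step 5 | (2S)-2-[(1R,3S,4R)-3-chloro-4-hydroxy-4-methylcyclohexyl]propane-1,2-diol | OC[C@@](C)(O)[C@@H]1CC[C@@](C)(O)[C@@H](Cl)C1
F4 | step 8 | (1R,2S,4R)-2-chloro-4-[(2S,3S)-4-[(2R)-3,3-dimethyloxiran-2-yl]-2-hydroxy-3-[(triethylsilyl)oxy]butan-2-yl]-1-methylcyclohexan-1-ol | CC1(C)O[C@@H]1C[C@H](O[Si](CC)(CC)CC)[C@@](C)(O)[C@@H]1CC[C@@](C)(O)[C@@H](Cl)C1
F5 | step 8 | (2S,3S,5S)-5-bromo-2-[(1R,3S,4R)-3-chloro-4-hydroxy-4-methylcyclohexyl]-6-methyl-3-[(triethylsilyl)oxy]heptane-2,6-diol | CC(C)(O)[C@@H](Br)C[C@H](O[Si](CC)(CC)CC)[C@@](C)(O)[C@@H]1CC[C@@](C)(O)[C@@H](Cl)C1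
F6 | step 9 | (2S,3S,5S)-5-bromo-2-[(1R,3S)-3-chloro-4-methylidenecyclohexyl]-2,6,6-trimethyl-3-[(triethylsilyl)oxy]oxane | CC1(C)O[C@@](C)([C@@H]2CCC(=C)[C@@H](Cl)C2)[C@@H](O[Si](CC)(CC)CC)C[C@@H]1Br
A1 | alternative 1 | (2S,3S)-6-methyl-2-[(1R)-4-methylcyclohex-3-en-1-yl]hept-5-ene-2,3-diol | CC(C)=CC[C@H](O)[C@@](C)(O)[C@@H]1CCC(C)=CC1
A2 | alternative 1 | (2S,3S,5S)-5-bromo-2,6,6-trimethyl-2-[(1R)-4-methylcyclohex-3-en-1-yl]oxan-3-ol | CC1(C)O[C@@](C)([C@@H]2CCC(C)=CC2)[C@@H](O)C[C@@H]1Br
A3 | alternative 1 | (2S,3S,5S)-5-bromo-2-[(1R,3S,4S)-3-bromo-4-chloro-4-methylcyclohexyl]-2,6,6-trimethyloxan-3-ol | CC1(C)O[C@@](C)([C@@H]2CC[C@](C)(Cl)[C@@H](Br)C2)[C@@H](O)C[C@@H]1Br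
A4 | alternative 2 | 1-[(1R)-4-methylcyclohex-3-en-1-yl]ethan-1-one | CC(=O)[C@@H]1CCC(C)=CC1
A5 | alternative 3 | (1S)-cyclohex-2-en-1-yl 2-[(4-methoxyphenyl)methoxy]propanoate | CC(OCc1ccc(OC)cc1)C(=O)O[C@@H]1C=CCCC1
A6 | alternative 3 | (2S)-2-[(1R)-cyclohex-2-en-1-yl]-2-[(4-methoxyphenyl)methoxy]propanoic acid | OC(=O)[C@@](C)(OCc1ccc(OC)cc1)[C@@H]1CCCC=C1
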